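(The numbers in the tables are calculated on assumed constants; the scatter is artificial.)

A one-step world, D going straight to J over a lasting L, has J ending at the charge; but Wednesday's flask, the one asked about, stood at 34.9 % with 0 % of D left, and Sunday's at 24.1 %, so I took D to pass through X, with L dying on the way.

| flask | D | L | remark | time |
|---|---|---|---|---|
| Wednesday's | 0.10 M | 15 mol% | the very flask that is asked about, followed so far |  |
| Sunday's | 0.067 M | 15 mol% | run made earlier |  |
| flask | 0.10 M | 15 mol% |  | 2.5 h |

| run | time / min | J / % | D / % |
|---|---|---|---|
| Wednesday's | 20.0 | 20.9 | 13.9 |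
| Wednesday's | 50.0 | 31.6 | 0 |
| Wednesday's | 90.0 | 35.6 | 0 |
| Wednesday's | 150 | 34.9 | 0 |
| Sunday's | 5.00 | 1.3 | 60.8 |
| Sunday's | 10.0 | 8.2 | 36.6 |
| Sunday's | 25.0 | 19.3 | 9.0 |
| Sunday's | 60.0 | 24.1 | 0 |

(standard deviation of a reading: 1 percentage point)
- ochre: at 2.5 h add D, 50.0 % of the amount charged, then wait 2.5 h
- red: at 2.5 h take out 90 % of the J then present, then wait 2.5 h
- teal: at 2.5 h add L, 100 % of the amount charged, then wait 2.5 h
- grey: change nothing and wait 2.5 h more
- what is taken out of J is counted as made
- candidate steps: D -> X; L + X -> L + J; L -> Z; L -> E; D -> Q
- additions bring no volume worth counting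
- J, in percent of the D first charged, at 2.5 h
- which option adds most J ("none" when 2 percentage points or less is all one gets) (ochre / red / teal / grey / none)
- J present, with what was taken out counted in, in percent of the D first charged, after red
- J present, with what was taken out counted in, in percent of the D first charged, after teal

I solved the two ends and joined them. From Sunday's D I read a decay constant of 0.0963 min⁻¹, and from the closing gap to Wednesday's plateau a death constant for L of 0.0482 min⁻¹. I called reach the pseudo-first-order rate of X loss on fresh L times the lifetime of L, that is, the number of e-folds of X one charge works through before dying. Sunday's early J, scaled to Wednesday's charge, gave reach times the share of D entering X as 0.960.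

An X born late meets thinned L, on average by the factor 0.666, so a share of 0.5 predicted a plateau of 36.1 %, close to the reading, with reach 1.92. Teal's fresh L acts on X already present, so the crude bracket for teal ran from 34.9 %, with no X left, to 75.1 %, with every D entering X. Shares of 40.0 % and 60.0 % missed the plateau by predicting 31.9 % and 39.3 %, which tightened it to 39.5 % to 54.9 %. I committed to teal at 47.8 %, with J at the asked time and after red staying near the plateau.

The forecast, "Teal wins", gave 35.2 % now, teal as best, 35.3 % after red and 66.5 % after teal, higher than my upper bound.

The flask gave 34.8 % now, teal as best, 34.8 % after red and 51.8 % after teal, lower than that bound.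

    D → X (k = 9.24 × 10⁻⁴ s⁻¹)
    L + X → L + J (k = 0.0889 M⁻¹ s⁻¹)
    L → Z (k = 8.45 × 10⁻⁴ s⁻¹)
    L → E (k = 1.23 × 10⁻⁶ s⁻¹)
    D → Q (k = 7.19 × 10⁻⁴ s⁻¹)

The step from L to Z has the largest single effect on teal's gain: the run without it shows 0 percentage points in place of 17 points. Wednesday's flask held X at 21.4 % after 150 min, and my reach turns that into a gain from teal of 18 points, against the 17 points found. The neighbour with 3.8 mol% of L has reach 0.486, which at my share gives 13.8 % of J; the computed flask gives 12.8 %.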